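**Retrosynthetic overview**
1. Target 31 ⇒ Heck union of vinyl carbinol 30 with bromodienamide 17; the ring enamide C–N bond ⇒ Cu-catalysed coupling of iodoenone 28 with dienamide 9.
2. Ring A (cyclohexenone) ⇒ ring expansion: Pd-catalysed Wagner–Meerwein 1,2-alkenyl shift of alkoxyallenyl cyclopentenol 22, which creates the quaternary carbon bearing O and vinyl; 22 ⇐ silyloxycyclopentenone 19 + lithiated allenyl ether from 18.
3. The secondary ring hydroxyl ⇐ hydride addition anti to the neighbouring ether; the bought carbinol centre relays chirality and ends as the enone carbonyl.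
4. Dienamide 9 ⇐ asymmetric allylic methylation, cross-metathesis, Wittig; amide 17 ⇐ glutaconaldehyde salt + aminocyclopentenolone from cyclopentane-1,3-dione.
5. Ring order: bought five-membered carbocycle → ring A by expansion → temporary dioxolane (removed); ring B (cyclopentenolone) is carried in from the dione.

Assumption: 18 and 19 are bought as their p-methoxybenzyl and silyl ethers, and the acetal carbon of 26–29 is an inconsequential epimer mixture left unspecified in the SMILES.

**Step 1**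
Reactants: 1 (E)-hept-2-en-1-ol
Product: 2 (E)-1-bromohept-2-ene
Conditions: PBr3, Et2O, −10 °C
Reagents that add atoms: phosphorus tribromide, BrP(Br)Br
Why: Alcohol-to-bromide substitution with PBr3 at low temperature occurs at the primary allylic carbon and keeps the E alkene.

**Step 2**
Reactants: 2 (E)-1-bromohept-2-ene
Product: 3 (R)-3-methylhept-1-ene
Conditions: MeMgBr, CuBr·SMe2 (1 mol %), (R,R)-Taniaphos (1.2 mol %), CH2Cl2, −75 °C
Reagents that add atoms: methylmagnesium bromide, C[Mg]Br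
Why: Copper-catalysed asymmetric allylic alkylation (SN2′) with a Grignard reagent gives the branched alkene, the ferrocenyl diphosphine (the antipode that delivers R) fixing the face of γ-attack and so the methyl-bearing centre.

**Step 3**
Reactants: 3 (R)-3-methylhept-1-ene; 4 methacrolein
Product: 5 (2E,4R)-2,4-dimethyloct-2-enal
Conditions: 4 (5 equiv), second-generation Hoveyda–Grubbs catalyst RuCl2(SIMes)(=CH-2-iPrOC6H4) (5 mol %), CH2Cl2, 40 °C
Reagents that add atoms: none
Why: Olefin cross-metathesis of a terminal alkene with excess methacrolein gives the thermodynamic E trisubstituted enal and does not touch the allylic stereocentre.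

**Step 4**
Reactants: 5 (2E,4R)-2,4-dimethyloct-2-enal; 6 2-bromopropanamide
Product: 9 (2E,4E,6R)-2,4,6-trimethyldeca-2,4-dienamide, via phosphonium bromide 7 (not isolated), via ylide 8 (not isolated)
Conditions: 6, PPh3, MeCN, 80 °C; then NaOH (aq)/CH2Cl2, 0 °C; then 5, CH2Cl2, 40 °C
Reagents that add atoms: none
Why: Wittig olefination with the amide-stabilised, α-methyl ylide gives the E trisubstituted alkene and delivers the primary amide directly.

**Step 5**
Reactants: 10 cyclopentane-1,3-dione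
Product: 11 2-(hydroxyimino)cyclopentane-1,3-dione
Conditions: NaNO2, AcOH–H2O, 0–5 °C
Reagents that add atoms: sodium nitrite, [Na+].[O-]N=O
Why: Nitrosation of the enolised 1,3-dione at its central carbon followed by tautomerisation gives the oxime.

**Step 6**
Reactants: 11 2-(hydroxyimino)cyclopentane-1,3-dione
Product: 12 2-amino-3-hydroxycyclopent-2-en-1-one hydrochloride
Conditions: H2 (3 atm), Pd/C (palladium on carbon), HCl, EtOH, rt
Reagents that add atoms: hydrogen chloride, Cl
Why: Catalytic hydrogenation of the oxime gives the amine, trapped as its hydrochloride so that the aminodione (enol form) does not self-condense.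

**Step 7**
Reactants: 13 glutaconaldehyde potassium salt
Product: 14 (2E,4E)-5-bromopenta-2,4-dienal
Conditions: PPh3, Br2, CH2Cl2, 0 °C → rt
Reagents that add atoms: bromine, BrBr
Why: Ph3PBr2 activates the enolate oxygen and bromide displaces it by addition–elimination (bromodeoxygenation of a vinylogous formate), giving the conjugated E,E bromodienal.

**Step 8**
Reactants: 14 (2E,4E)-5-bromopenta-2,4-dienal
Product: 15 (2E,4E)-5-bromopenta-2,4-dienoic acid
Conditions: NaClO2, NaH2PO4, 2-methylbut-2-ene, t-BuOH–H2O, rt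
Reagents that add atoms: sodium chlorite, [Na+].[O-]Cl=O
Why: Pinnick oxidation converts the enal into the acid without touching the bromodiene, the alkene scavenger removing HOCl.

**Step 9**
Reactants: 15 (2E,4E)-5-bromopenta-2,4-dienoic acid; 12 2-amino-3-hydroxycyclopent-2-en-1-one hydrochloride
Product: 17 (2E,4E)-5-bromo-N-(2-hydroxy-5-oxocyclopent-1-en-1-yl)penta-2,4-dienamide, via acid chloride 16 (not isolated)
Conditions: (COCl)2, DMF (cat.), CH2Cl2, 0 °C → rt; then 12, pyridine, THF, 0 °C → rt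
Reagents that add atoms: none
Why: Amide formation through the acid chloride, the amine nitrogen of the aminocyclopentenolone being acylated in preference to the vinylogous acid oxygen.

**Step 10**
Reactants: 18 1-methoxy-4-[(prop-2-yn-1-yloxy)methyl]benzene; 19 (R)-4-[(tert-butyldimethylsilyl)oxy]cyclopent-2-en-1-one
Product: 22 (1S,4R)-4-[(tert-butyldimethylsilyl)oxy]-1-{1-[(4-methoxyphenyl)methoxy]propa-1,2-dien-1-yl}cyclopent-2-en-1-ol, via allenyl ether 20 (not isolated), via lithioallene 21 (not isolated)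
Conditions: KOtBu (0.2 equiv), THF, rt; then n-BuLi, −78 °C; then 19, −78 °C; NH4Cl (aq)
Reagents that add atoms: none
Why: Base-catalysed propargyl-to-allenyl ether isomerisation, α-lithiation of the alkoxyallene and 1,2-addition to the enone carbonyl anti to the silyloxy group set the 1S carbinol centre (hydroxyl cis to OTBS).

**Step 11**
Reactants: 22 (1S,4R)-4-[(tert-butyldimethylsilyl)oxy]-1-{1-[(4-methoxyphenyl)methoxy]propa-1,2-dien-1-yl}cyclopent-2-en-1-ol
Product: 23 (2R,5R)-5-[(tert-butyldimethylsilyl)oxy]-2-ethenyl-2-[(4-methoxyphenyl)methoxy]cyclohex-3-en-1-one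
Conditions: Pd2(dba)3·CHCl3 (2.5 mol %), enantiopure DACH-phenyl Trost ligand (7.5 mol %), PhCO2H (10 mol %), Et3N (10 mol %), ClCH2CH2Cl, 50 °C
Reagents that add atoms: none
Why: Proposed new method: a palladium hydride (zerovalent palladium plus PhCO2H) adds to the alkoxyallene to give an alkoxy-substituted π-allylpalladium complex whose oxygen-bearing terminus is oxocarbenium-like; the adjacent carbinol then drives a Wagner–Meerwein (semipinacol) 1,2-shift of the ring alkenyl carbon (π-assisted, hence preferred over the CH2) onto that terminus anti to palladium, which expands the five- to the six-membered ring, creates the ketone and leaves the vinyl group, C=O formation and loss of the allene supplying the driving force that ring strain supplies in the closest known reaction, the palladium-catalysed asymmetric ring expansion of alkoxyallenyl cyclobutanols to 2-alkoxy-2-vinylcyclopentanones (unknown for unstrained cyclopentenols and for alkenyl migration); the quaternary centre is set 2R because the shift is suprafacial from the 1S carbinol carbon through the rotamer with the ether oxygen gauche to the carbinol hydroxyl, which places the ether on the face of the former hydroxyl (cis to OTBS) and the vinyl group on the opposite face, the ligand antipode being the one whose allyl-face preference matches this.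

**Step 12**
Reactants: 23 (2R,5R)-5-[(tert-butyldimethylsilyl)oxy]-2-ethenyl-2-[(4-methoxyphenyl)methoxy]cyclohex-3-en-1-one
Product: 24 (1S,2R,5R)-5-[(tert-butyldimethylsilyl)oxy]-2-ethenyl-2-[(4-methoxyphenyl)methoxy]cyclohex-3-en-1-ol
Conditions: NaBH4, MeOH–CH2Cl2, −40 °C
Reagents that add atoms: none
Why: Non-chelating hydride reduction in which NaBH4 attacks anti to the pseudo-axial α-alkoxy group (Felkin–Anh, polar effect), the face also left open by the cis silyloxy group, so the new 1S carbinol is cis to the neighbouring ether oxygen.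

**Step 13**
Reactants: 24 (1S,2R,5R)-5-[(tert-butyldimethylsilyl)oxy]-2-ethenyl-2-[(4-methoxyphenyl)methoxy]cyclohex-3-en-1-ol
Product: 25 (1S,3R,6R)-6-ethenyl-6-[(4-methoxyphenyl)methoxy]cyclohex-4-ene-1,3-diol
Conditions: Bu4NF, THF, 0 °C
Reagents that add atoms: none
Why: Fluoride-mediated desilylation frees the allylic alcohol and leaves the benzylic ether and both alkenes untouched.

**Step 14**
Reactants: 25 (1S,3R,6R)-6-ethenyl-6-[(4-methoxyphenyl)methoxy]cyclohex-4-ene-1,3-diol
Product: 27 (3aS,7aR)-7a-ethenyl-2-(4-methoxyphenyl)-3a,7a-dihydro-1,3-benzodioxol-5(4H)-one, via acetal alcohol 26 (not isolated)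
Conditions: DDQ (1.2 equiv), 4 Å MS, CH2Cl2, 0 °C; then MnO2, rt
Reagents that add atoms: none
Why: DDQ oxidises the p-methoxybenzyl ether to an oxocarbenium ion that the cis-vicinal hydroxyl traps as the five-membered acetal (oxidative acetalisation, protecting the diol), and MnO2 then oxidises the remaining allylic alcohol to the enone, erasing the relay stereocentre.

**Step 15**
Reactants: 27 (3aS,7aR)-7a-ethenyl-2-(4-methoxyphenyl)-3a,7a-dihydro-1,3-benzodioxol-5(4H)-one
Product: 28 (3aS,7aR)-7a-ethenyl-6-iodo-2-(4-methoxyphenyl)-3a,7a-dihydro-1,3-benzodioxol-5(4H)-one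
Conditions: I2, pyridine–CH2Cl2, 0 °C → rt
Reagents that add atoms: iodine, II
Why: Johnson α-iodination of the enone (pyridine conjugate addition, iodination of the enolate, elimination) functionalises only the enone α-carbon.

**Step 16**
Reactants: 28 (3aS,7aR)-7a-ethenyl-6-iodo-2-(4-methoxyphenyl)-3a,7a-dihydro-1,3-benzodioxol-5(4H)-one; 9 (2E,4E,6R)-2,4,6-trimethyldeca-2,4-dienamide
Product: 29 (2E,4E,6R)-N-[(3aS,7aR)-7a-ethenyl-2-(4-methoxyphenyl)-5-oxo-3a,4,5,7a-tetrahydro-1,3-benzodioxol-6-yl]-2,4,6-trimethyldeca-2,4-dienamide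
Conditions: CuI (10 mol %), MeNHCH2CH2NHMe (20 mol %), K2CO3, toluene, 60 °C
Reagents that add atoms: none
Why: Copper-catalysed Goldberg-type amidation of the activated vinyl iodide by the primary amide forms the enamide C–N bond, with the acetal holding back β-elimination of the ring oxygen.

**Step 17**
Reactants: 29 (2E,4E,6R)-N-[(3aS,7aR)-7a-ethenyl-2-(4-methoxyphenyl)-5-oxo-3a,4,5,7a-tetrahydro-1,3-benzodioxol-6-yl]-2,4,6-trimethyldeca-2,4-dienamide
Product: 30 (2E,4E,6R)-N-[(3R,4S)-3-ethenyl-3,4-dihydroxy-6-oxocyclohex-1-en-1-yl]-2,4,6-trimethyldeca-2,4-dienamide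
Conditions: AcOH–H2O (4:1), rt
Reagents that add atoms: none
Why: Mild acid hydrolysis of the electron-rich benzylidene acetal releases the cis diol without ionising the tertiary allylic alcohol.

**Step 18**
Reactants: 30 (2E,4E,6R)-N-[(3R,4S)-3-ethenyl-3,4-dihydroxy-6-oxocyclohex-1-en-1-yl]-2,4,6-trimethyldeca-2,4-dienamide; 17 (2E,4E)-5-bromo-N-(2-hydroxy-5-oxocyclopent-1-en-1-yl)penta-2,4-dienamide
Product: 31 (2E,4E,6R)-N-[(3R,4S)-3,4-dihydroxy-3-[(1E,3E,5E)-7-[(2-hydroxy-5-oxocyclopent-1-en-1-yl)amino]-7-oxohepta-1,3,5-trien-1-yl]-6-oxocyclohex-1-en-1-yl]-2,4,6-trimethyldeca-2,4-dienamide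
Conditions: Pd(OAc)2 (10 mol %), Ag2CO3, DMF, 40 °C
Reagents that add atoms: none
Why: Silver-promoted Mizoroki–Heck coupling of the bromodiene with the terminal vinyl group of the tertiary allylic alcohol (insertion at CH2, syn β-hydride elimination) gives the new E alkene and completes the E,E,E triene under nearly neutral conditions.

**Compound list**
1 | (E)-hept-2-en-1-ol | CCCC/C=C/CO | starting material
2 | (E)-1-bromohept-2-ene | CCCC/C=C/CBr | intermediate
3 | (R)-3-methylhept-1-ene | CCCC[C@@H](C)C=C | intermediate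
4 | methacrolein (2-methylprop-2-enal) | CC(=C)C=O | starting material
5 | (2E,4R)-2,4-dimethyloct-2-enal | CCCC[C@@H](C)/C=C(\C)C=O | intermediate
6 | 2-bromopropanamide (racemic) | CC(Br)C(N)=O | starting material
7 | (1-amino-1-oxopropan-2-yl)triphenylphosphonium bromide | CC(C(N)=O)[P+](c1ccccc1)(c1ccccc1)c1ccccc1.[Br-] | intermediate
8 | 2-(triphenyl-λ5-phosphanylidene)propanamide | CC(C(N)=O)=P(c1ccccc1)(c1ccccc1)c1ccccc1 | intermediate
9 | (2E,4E,6R)-2,4,6-trimethyldeca-2,4-dienamide | CCCC[C@@H](C)/C=C(C)/C=C(\C)C(N)=O | intermediate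
10 | cyclopentane-1,3-dione | O=C1CCC(=O)C1 | starting material
11 | 2-(hydroxyimino)cyclopentane-1,3-dione | O=C1CCC(=O)C1=NO | intermediate
12 | 2-amino-3-hydroxycyclopent-2-en-1-one hydrochloride | Cl.NC1=C(O)CCC1=O | intermediate
13 | potassium (1E,3E)-5-oxopenta-1,3-dien-1-olate (glutaconaldehyde potassium salt) | [K+].[O-]/C=C/C=C/C=O | starting material
14 | (2E,4E)-5-bromopenta-2,4-dienal | Br/C=C/C=C/C=O | intermediate
15 | (2E,4E)-5-bromopenta-2,4-dienoic acid | Br/C=C/C=C/C(O)=O | intermediate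
16 | (2E,4E)-5-bromopenta-2,4-dienoyl chloride | Br/C=C/C=C/C(Cl)=O | intermediate
17 | (2E,4E)-5-bromo-N-(2-hydroxy-5-oxocyclopent-1-en-1-yl)penta-2,4-dienamide | Br/C=C/C=C/C(=O)NC1=C(O)CCC1=O | intermediate
18 | 1-methoxy-4-[(prop-2-yn-1-yloxy)methyl]benzene (p-methoxybenzyl ether of propargyl alcohol) | C#CCOCc1ccc(OC)cc1 | starting material
19 | (R)-4-[(tert-butyldimethylsilyl)oxy]cyclopent-2-en-1-one | O=C1C=C[C@H](O[Si](C)(C)C(C)(C)C)C1 | starting material
20 | 1-methoxy-4-[(propa-1,2-dien-1-yloxy)methyl]benzene | C=C=COCc1ccc(OC)cc1 | intermediate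
21 | {1-[(4-methoxyphenyl)methoxy]propa-1,2-dien-1-yl}lithium | [Li]C(=C=C)OCc1ccc(OC)cc1 | intermediate
22 | (1S,4R)-4-[(tert-butyldimethylsilyl)oxy]-1-{1-[(4-methoxyphenyl)methoxy]propa-1,2-dien-1-yl}cyclopent-2-en-1-ol | O[C@]1(C(=C=C)OCc2ccc(OC)cc2)C=C[C@H](O[Si](C)(C)C(C)(C)C)C1 | intermediate
23 | (2R,5R)-5-[(tert-butyldimethylsilyl)oxy]-2-ethenyl-2-[(4-methoxyphenyl)methoxy]cyclohex-3-en-1-one | C1=C[C@](OCc2ccc(OC)cc2)(C=C)C(=O)C[C@H]1O[Si](C)(C)C(C)(C)C | intermediate
24 | (1S,2R,5R)-5-[(tert-butyldimethylsilyl)oxy]-2-ethenyl-2-[(4-methoxyphenyl)methoxy]cyclohex-3-en-1-ol | C1=C[C@](OCc2ccc(OC)cc2)(C=C)[C@@H](O)C[C@H]1O[Si](C)(C)C(C)(C)C | intermediate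
25 | (1S,3R,6R)-6-ethenyl-6-[(4-methoxyphenyl)methoxy]cyclohex-4-ene-1,3-diol (all three oxygens cis) | C1=C[C@](OCc2ccc(OC)cc2)(C=C)[C@@H](O)C[C@H]1O | intermediate
26 | (3aS,5R,7aR)-7a-ethenyl-2-(4-methoxyphenyl)-3a,4,5,7a-tetrahydro-1,3-benzodioxol-5-ol (acetal carbon: epimer mixture) | C1=C[C@](OC(c2ccc(OC)cc2)O3)(C=C)[C@@H]3C[C@H]1O | intermediate
27 | (3aS,7aR)-7a-ethenyl-2-(4-methoxyphenyl)-3a,7a-dihydro-1,3-benzodioxol-5(4H)-one (acetal carbon: epimer mixture) | C1=C[C@](OC(c2ccc(OC)cc2)O3)(C=C)[C@@H]3CC1=O | intermediate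
28 | (3aS,7aR)-7a-ethenyl-6-iodo-2-(4-methoxyphenyl)-3a,7a-dihydro-1,3-benzodioxol-5(4H)-one (acetal carbon: epimer mixture) | IC1=C[C@](OC(c2ccc(OC)cc2)O3)(C=C)[C@@H]3CC1=O | intermediate
29 | (2E,4E,6R)-N-[(3aS,7aR)-7a-ethenyl-2-(4-methoxyphenyl)-5-oxo-3a,4,5,7a-tetrahydro-1,3-benzodioxol-6-yl]-2,4,6-trimethyldeca-2,4-dienamide (acetal carbon: epimer mixture) | CCCC[C@@H](C)/C=C(C)/C=C(\C)C(=O)NC1=C[C@](OC(c2ccc(OC)cc2)O3)(C=C)[C@@H]3CC1=O | intermediate
30 | (2E,4E,6R)-N-[(3R,4S)-3-ethenyl-3,4-dihydroxy-6-oxocyclohex-1-en-1-yl]-2,4,6-trimethyldeca-2,4-dienamide | CCCC[C@@H](C)/C=C(C)/C=C(\C)C(=O)NC1=C[C@](O)(C=C)[C@@H](O)CC1=O | intermediate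
31 | (2E,4E,6R)-N-[(3R,4S)-3,4-dihydroxy-3-[(1E,3E,5E)-7-[(2-hydroxy-5-oxocyclopent-1-en-1-yl)amino]-7-oxohepta-1,3,5-trien-1-yl]-6-oxocyclohex-1-en-1-yl]-2,4,6-trimethyldeca-2,4-dienamide | CCCC[C@@H](C)/C=C(C)/C=C(\C)C(=O)NC1=C[C@](O)(/C=C/C=C/C=C/C(=O)NC2=C(O)CCC2=O)[C@@H](O)CC1=O | target

**Step count**
Total: 18 steps. Longest linear sequence: 9 steps (steps 10–18, from 18 and 19 to 31). The dienamide branch (steps 1–4) joins at step 16 and the bromodienamide branch (steps 5–9) at step 18.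

**Three steps most likely to fail**

Step 11 (the proposed ring expansion; the unstrained ring may not migrate, or the hydroxyl may close onto the allyl unit instead). Fallback, known chemistry only, from dienamide 9 back to vinyl carbinol 30: 9 is N-arylated with commercial 3-iodophenol (CuI, trans-N,N′-dimethylcyclohexane-1,2-diamine, K3PO4, dioxane, 90 °C) to the anilide (2E,4E,6R)-N-(3-hydroxyphenyl)-2,4,6-trimethyldeca-2,4-dienamide F1. PhI(OAc)2 in MeOH oxidises the free para position of the phenol to the quinone monoketal (2E,4E,6R)-N-(6,6-dimethoxy-3-oxocyclohexa-1,4-dien-1-yl)-2,4,6-trimethyldeca-2,4-dienamide F2. Phase-transfer epoxidation of the unsubstituted enone (t-BuOOH, NaOH, toluene, N-benzylcinchonidinium chloride or its pseudoenantiomeric cinchoninium salt, whichever gives the 1S,6R epoxide) gives (2E,4E,6R)-N-[(1S,6R)-5,5-dimethoxy-2-oxo-7-oxabicyclo[4.1.0]hept-3-en-4-yl]-2,4,6-trimethyldeca-2,4-dienamide F3. Vinylmagnesium bromide (3 equiv, THF, −78 °C) adds to the ketone anti to the epoxide to give (2E,4E,6R)-N-[(1R,5R,6S)-5-ethenyl-5-hydroxy-2,2-dimethoxy-7-oxabicyclo[4.1.0]hept-3-en-3-yl]-2,4,6-trimethyldeca-2,4-dienamide F4. Montmorillonite K10 in CH2Cl2 unmasks the ketone to give (2E,4E,6R)-N-[(1R,5R,6S)-5-ethenyl-5-hydroxy-2-oxo-7-oxabicyclo[4.1.0]hept-3-en-3-yl]-2,4,6-trimethyldeca-2,4-dienamide F5. Na[PhSeB(OEt)3] (from (PhSe)2 and NaBH4 in EtOH, AcOH) then cleaves the epoxy ketone reductively at the carbon next to the carbonyl and gives 30.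

Step 12 (the face of hydride attack rests on a conformational argument; the wrong epimer cannot form the acetal of step 14). Fallback from ketone 23 back to diol 25: HF·pyridine in THF removes the silyl group to give (2R,5R)-2-ethenyl-5-hydroxy-2-[(4-methoxyphenyl)methoxy]cyclohex-3-en-1-one F6. Et2BOMe and NaBH4 (THF–MeOH, −78 °C, Narasaka–Prasad reduction) then reduce the ketone through the boron chelate of the β-hydroxy ketone to the syn-1,3-diol, which is 25, so the face is fixed by chelation to the relay hydroxyl and no longer by the ether.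

Step 18 (Heck coupling on the unprotected β-hydroxy ketone with an acidic coupling partner). Fallback from 30 back to 31: cross-metathesis of 30 with vinylboronic acid pinacol ester (second-generation Hoveyda–Grubbs catalyst, CH2Cl2, 40 °C) gives the E-alkenylboronate (2E,4E,6R)-N-[(3R,4S)-3,4-dihydroxy-6-oxo-3-[(E)-2-(4,4,5,5-tetramethyl-1,3,2-dioxaborolan-2-yl)ethenyl]cyclohex-1-en-1-yl]-2,4,6-trimethyldeca-2,4-dienamide F7. Suzuki–Miyaura coupling of F7 with 17 (Pd(PPh3)4, K3PO4, THF–H2O, rt) then gives 31.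

**Further compounds**
F1 | step 11 | (2E,4E,6R)-N-(3-hydroxyphenyl)-2,4,6-trimethyldeca-2,4-dienamide | CCCC[C@@H](C)/C=C(C)/C=C(\C)C(=O)Nc1cccc(O)c1
F2 | step 11 | (2E,4E,6R)-N-(6,6-dimethoxy-3-oxocyclohexa-1,4-dien-1-yl)-2,4,6-trimethyldeca-2,4-dienamide | CCCC[C@@H](C)/C=C(C)/C=C(\C)C(=O)NC1=CC(=O)C=CC1(OC)OC
F3 | step 11 | (2E,4E,6R)-N-[(1S,6R)-5,5-dimethoxy-2-oxo-7-oxabicyclo[4.1.0]hept-3-en-4-yl]-2,4,6-trimethyldeca-2,4-dienamide | CCCC[C@@H](C)/C=C(C)/C=C(\C)C(=O)NC1=CC(=O)[C@H]3O[C@H]3C1(OC)OC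
F4 | step 11 | (2E,4E,6R)-N-[(1R,5R,6S)-5-ethenyl-5-hydroxy-2,2-dimethoxy-7-oxabicyclo[4.1.0]hept-3-en-3-yl]-2,4,6-trimethyldeca-2,4-dienamide | CCCC[C@@H](C)/C=C(C)/C=C(\C)C(=O)NC1=C[C@](O)(C=C)[C@H]3O[C@H]3C1(OC)OC
F5 | step 11 | (2E,4E,6R)-N-[(1R,5R,6S)-5-ethenyl-5-hydroxy-2-oxo-7-oxabicyclo[4.1.0]hept-3-en-3-yl]-2,4,6-trimethyldeca-2,4-dienamide | CCCC[C@@H](C)/C=C(C)/C=C(\C)C(=O)NC1=C[C@](O)(C=C)[C@H]3O[C@H]3C1=O
F6 | step 12 | (2R,5R)-2-ethenyl-5-hydroxy-2-[(4-methoxyphenyl)methoxy]cyclohex-3-en-1-one | C1=C[C@](OCc2ccc(OC)cc2)(C=C)C(=O)C[C@H]1O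
F7 | step 18 | (2E,4E,6R)-N-[(3R,4S)-3,4-dihydroxy-6-oxo-3-[(E)-2-(4,4,5,5-tetramethyl-1,3,2-dioxaborolan-2-yl)ethenyl]cyclohex-1-en-1-yl]-2,4,6-trimethyldeca-2,4-dienamide | CCCC[C@@H](C)/C=C(C)/C=C(\C)C(=O)NC1=C[C@](O)(/C=C/B2OC(C)(C)C(C)(C)O2)[C@@H](O)CC1=O
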